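**Retrosynthetic overview**

1. The enone comes from oxidation of an allylic alcohol, made by adding a 2-lithioalkene tail (built from 4-bromo-2-methylbut-1-ene and 2,3-dibromopropene) to a 1,2-dioxane aldehyde.
2. The aldehyde comes from terminal (aldehyde-selective) Wacker oxidation of a 6-allyl-1,2-dioxane, which comes from allylsilane addition to the C6 peroxycarbenium ion of a 6-methoxy peroxyketal (sets C6, 1,4-cis to the C3 side chain).
3. Key step: the peroxyketal comes from ring expansion of a cis-β-lactone (oxetan-2-one) to the 1,2-dioxane by a tethered hydroperoxy ketal (SN2 at the lactone C4 with inversion, sets C3 and releases the C2 propanoate).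
4. The hydroperoxy ketal comes from methanolic ozonolysis of an isopropenyl group; the β-lactone comes from a catalytic asymmetric propanoyl chloride–aldehyde cyclocondensation with 4-methylpent-4-enal (sets C2 and the lactone C4).
5. Ring order: the oxetan-2-one is made first and is then expanded into the 1,2-dioxane, the only ring of the target.

Assumption: 4-methylpent-4-enal is bought as a catalogue compound, and O-trimethylsilylquinidine gives the (3S,4R)-cis-β-lactone (the pseudo-enantiomeric O-trimethylsilylquinine is used if the sense proves opposite).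

**Route**

Step 1
Reactants: 1 4-methylpent-4-enal; 2 propanoyl chloride
Product: 4 (3S,4R)-3-methyl-4-(3-methylbut-3-en-1-yl)oxetan-2-one, via methylketene 3 (not isolated)
Conditions: O-trimethylsilylquinidine (10 mol %), LiClO4 (0.5 equiv), i-Pr2NEt (2.5 equiv), CH2Cl2/Et2O, −78 °C
Reagents that add atoms: none
Why: Catalytic asymmetric acyl halide–aldehyde cyclocondensation (Wynberg/Nelson-type formal [2+2] of in situ methylketene 3 through an ammonium enolate aldol–lactonisation) gives cis-3,4-disubstituted β-lactones in high ee and dr, the alkaloid catalyst setting both centres as (3S,4R).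

Step 2
Reactants: 4 (3S,4R)-3-methyl-4-(3-methylbut-3-en-1-yl)oxetan-2-one
Product: 6 (3S,4R)-4-(3-hydroperoxy-3-methoxybutyl)-3-methyloxetan-2-one, via carbonyl oxide 5 (not isolated)
Conditions: O3, CH2Cl2/MeOH (4:1), −78 °C; N2 purge; concentrate below 20 °C
Reagents that add atoms: ozone, O=[O+][O-]; methanol, CO
Why: Criegee ozonolysis in a participating solvent, in which the ketone oxide 5 from the 1,1-disubstituted alkene is trapped by methanol as the α-methoxy hydroperoxide (both ketal epimers, of no consequence) while the β-lactone and its two stereocentres are untouched.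

Step 3
Reactants: 6 (3S,4R)-4-(3-hydroperoxy-3-methoxybutyl)-3-methyloxetan-2-one
Product: 8 methyl (2S)-2-[(3S)-6-methoxy-6-methyl-1,2-dioxan-3-yl]propanoate, via caesium carboxylate 7 (not isolated)
Conditions: Cs2CO3 (1.5 equiv), DMF (0.01 M), 0 °C to rt; then MeI (3 equiv), rt
Reagents that add atoms: iodomethane, CI
Why: Proposed new method: the caesium peroxide of 6 attacks C4 of the strained oxetan-2-one from the rear in a 6-exo-tet SN2 reaction with the carboxylate as leaving group, so the four-membered lactone is expanded to the 1,2-dioxane with inversion at that carbon (4R of the lactone becomes 3S of the dioxane) while C2 is untouched; acyl attack would need an eight-membered ring, the methoxy ketal blocks the competing five-membered ether closure, and iodomethane then esterifies carboxylate 7 in the same flask; the closest known reaction types are alkyl–oxygen SN2 opening of β-lactones by azide, thiolate or carboxylate nucleophiles, the Mead-type ring expansion of keto-β-lactones to tetrahydrofurans, and base-mediated 6-exo alkylation of hydroperoxy ketals by sulfonates.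

Step 4
Reactants: 8 methyl (2S)-2-[(3S)-6-methoxy-6-methyl-1,2-dioxan-3-yl]propanoate; 9 allyltrimethylsilane
Product: 11 methyl (2S)-2-[(3S,6R)-6-methyl-6-(prop-2-en-1-yl)-1,2-dioxan-3-yl]propanoate, via peroxycarbenium ion 10 (not isolated)
Conditions: 9 (3 equiv), TMSOTf (0.2 equiv), CH2Cl2, −78 °C
Reagents that add atoms: none
Why: Hosomi–Sakurai-type allylation of a peroxyketal through peroxycarbenium ion 10; axial attack on the half-chair whose C3 side chain is pseudo-equatorial (the 1,4-cis rule of 4-alkyl tetrahydropyranyl cations) places allyl cis to the side chain and methyl equatorial, which is 6R.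

Step 5
Reactants: 11 methyl (2S)-2-[(3S,6R)-6-methyl-6-(prop-2-en-1-yl)-1,2-dioxan-3-yl]propanoate
Product: 12 methyl (2S)-2-[(3S,6R)-6-methyl-6-(3-oxopropyl)-1,2-dioxan-3-yl]propanoate
Conditions: PdCl2(PhCN)2 (10 mol %), CuCl2·2H2O (10 mol %), AgNO2 (5 mol %), O2 (1 atm), t-BuOH/MeNO2 (15:1), rt
Reagents that add atoms: dioxygen, O=O
Why: Nitrite-modified aldehyde-selective (anti-Markovnikov) Wacker oxidation, whose terminal selectivity is reinforced by the homoallylic peroxide oxygen; the divalent palladium and copper salts do not reduce the dialkyl peroxide and no stereocentre is touched.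

Step 6
Reactants: 13 4-bromo-2-methylbut-1-ene; 14 2,3-dibromoprop-1-ene
Product: 16 2-bromo-6-methylhepta-1,6-diene, via Grignard reagent 15 (not isolated)
Conditions: Mg, THF, rt; then 14, CuI (5 mol %), 0 °C
Reagents that add atoms: none
Why: Grignard formation followed by copper-catalysed allylic substitution on 2,3-dibromopropene (the classical 2-bromoalk-1-ene synthesis), in which the vinylic bromide stays intact.

Step 7
Reactants: 16 2-bromo-6-methylhepta-1,6-diene
Product: 18 6-bromo-2-methylhept-6-en-2-ol, via organomercurial 17 (not isolated)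
Conditions: Hg(OAc)2, THF/H2O (1:1), rt; then NaBH4, aq NaOH, 0 °C
Reagents that add atoms: water, O
Why: Markovnikov oxymercuration–demercuration hydrates the electron-rich 1,1-dialkyl alkene and leaves the electron-poor 2-bromoalkene alone.

Step 8
Reactants: 12 methyl (2S)-2-[(3S,6R)-6-methyl-6-(3-oxopropyl)-1,2-dioxan-3-yl]propanoate; 18 6-bromo-2-methylhept-6-en-2-ol
Product: 20 methyl (2S)-2-[(3S,6S)-6-(3,7-dihydroxy-7-methyl-4-methylideneoctyl)-6-methyl-1,2-dioxan-3-yl]propanoate, via dilithio species 19 (not isolated)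
Conditions: 18 (1.3 equiv), t-BuLi (3.9 equiv), Et2O, −78 °C; then 12, −78 °C, 15 min; H2O
Reagents that add atoms: none
Why: O-lithiation and bromine–lithium exchange give 2-lithioalkene 19, whose 1,2-addition to the aldehyde at −78 °C is far faster than attack on the ester or the hindered dialkyl peroxide; the carbinol centre forms as a mixture that step 9 removes (the 6S label is only a priority change, the geometry at C6 is that of 12).

Step 9
Reactants: 20 methyl (2S)-2-[(3S,6S)-6-(3,7-dihydroxy-7-methyl-4-methylideneoctyl)-6-methyl-1,2-dioxan-3-yl]propanoate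
Product: 21 aikupikoxide D
Conditions: Dess–Martin periodinane (1.3 equiv), CH2Cl2, 0 °C to rt
Reagents that add atoms: none
Why: Dess–Martin oxidation of the secondary allylic alcohol to the α-methylene ketone; the tertiary alcohol, ester and peroxide are inert and no stereocentre is epimerisable under these conditions.

**Compound list**

1 | 4-methylpent-4-enal | C=C(C)CCC=O | starting material
2 | propanoyl chloride | CCC(=O)Cl | starting material
3 | methylketene (prop-1-en-1-one) | CC=C=O | intermediate
4 | (3S,4R)-3-methyl-4-(3-methylbut-3-en-1-yl)oxetan-2-one | C[C@H]1[C@@H](CCC(C)=C)OC1=O | intermediate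
5 | carbonyl oxide (O-oxide of (3S,4R)-3-methyl-4-(3-oxobutyl)oxetan-2-one) | C[C@H]1[C@@H](CCC(C)=[O+][O-])OC1=O | intermediate
6 | (3S,4R)-4-(3-hydroperoxy-3-methoxybutyl)-3-methyloxetan-2-one (both ketal epimers) | C[C@H]1[C@@H](CCC(C)(OC)OO)OC1=O | intermediate
7 | caesium (2S)-2-[(3S)-6-methoxy-6-methyl-1,2-dioxan-3-yl]propanoate | COC1(C)CC[C@@H]([C@H](C)C(=O)[O-])OO1.[Cs+] | intermediate
8 | methyl (2S)-2-[(3S)-6-methoxy-6-methyl-1,2-dioxan-3-yl]propanoate (both C6 epimers) | COC1(C)CC[C@@H]([C@H](C)C(=O)OC)OO1 | intermediate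
9 | allyltrimethylsilane | C=CC[Si](C)(C)C | starting material
10 | (6S)-6-[(2S)-1-methoxy-1-oxopropan-2-yl]-3-methyl-1,2-dioxan-3-ylium (peroxycarbenium ion) | C[C+]1CC[C@@H]([C@H](C)C(=O)OC)OO1 | intermediate
11 | methyl (2S)-2-[(3S,6R)-6-methyl-6-(prop-2-en-1-yl)-1,2-dioxan-3-yl]propanoate | C=CC[C@@]1(C)CC[C@@H]([C@H](C)C(=O)OC)OO1 | intermediate
12 | methyl (2S)-2-[(3S,6R)-6-methyl-6-(3-oxopropyl)-1,2-dioxan-3-yl]propanoate | O=CCC[C@@]1(C)CC[C@@H]([C@H](C)C(=O)OC)OO1 | intermediate
13 | 4-bromo-2-methylbut-1-ene | C=C(C)CCBr | starting material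
14 | 2,3-dibromoprop-1-ene | C=C(Br)CBr | starting material
15 | (3-methylbut-3-en-1-yl)magnesium bromide | C=C(C)CC[Mg]Br | intermediate
16 | 2-bromo-6-methylhepta-1,6-diene | C=C(Br)CCCC(C)=C | intermediate
17 | acetoxy(6-bromo-2-hydroxy-2-methylhept-6-en-1-yl)mercury | C=C(Br)CCCC(C)(O)C[Hg]OC(C)=O | intermediate
18 | 6-bromo-2-methylhept-6-en-2-ol | C=C(Br)CCCC(C)(C)O | intermediate
19 | lithium 6-lithio-2-methylhept-6-en-2-olate | C=C([Li])CCCC(C)(C)O[Li] | intermediate
20 | methyl (2S)-2-[(3S,6S)-6-(3,7-dihydroxy-7-methyl-4-methylideneoctyl)-6-methyl-1,2-dioxan-3-yl]propanoate (both carbinol epimers) | C=C(CCCC(C)(C)O)C(O)CC[C@@]1(C)CC[C@@H]([C@H](C)C(=O)OC)OO1 | intermediate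
21 | aikupikoxide D, methyl (2S)-2-[(3S,6R)-6-(7-hydroxy-7-methyl-4-methylidene-3-oxooctyl)-6-methyl-1,2-dioxan-3-yl]propanoate | C=C(CCCC(C)(C)O)C(=O)CC[C@@]1(C)CC[C@@H]([C@H](C)C(=O)OC)OO1 | target

**Step count**

Total steps: 9. Longest linear sequence: 7 (steps 1, 2, 3, 4, 5, 8, 9); steps 6 and 7 make the tail.

**Three steps most likely to fail**

Step 3 (the proposed ring expansion). Possible failures are intermolecular acyl attack of the peroxide anion on the lactone, elimination to the unsaturated acid, or a sluggish SN2 at the branched secondary carbon. The fallback uses known chemistry, sets out from 4 and comes back at 8. Lactone 4 is opened at the acyl carbon with retention (NaOMe, MeOH, 0 °C) to methyl (2S,3R)-3-hydroxy-2,6-dimethylhept-6-enoate F1. Mesylation (MsCl, Et3N) gives methyl (2S,3R)-2,6-dimethyl-3-(methylsulfonyloxy)hept-6-enoate F2. Ozonolysis in CH2Cl2/MeOH as in step 2 gives methyl (2S,3R)-6-hydroperoxy-6-methoxy-2-methyl-3-(methylsulfonyloxy)heptanoate F3. KOt-Bu with 18-crown-6 in toluene at 0 °C then closes the 1,2-dioxane by the established 6-exo displacement of a secondary sulfonate by a hydroperoxy-ketal anion, with the same inversion, to give 8. Competing E1cB loss of the mesylate is the price of this route.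

Step 4 (allylation of the peroxycarbenium ion). The weakly nucleophilic allylsilane may lose to Hock-type fragmentation of the ketone-derived peroxyketal, or the cis selectivity may be lower than the model predicts. The fallback sets out from 8 and comes back at 12, so it also bypasses step 5. A far more nucleophilic silyl enol ether, tert-butyldimethyl(vinyloxy)silane, is added under the same TMSOTf catalysis (Mukaiyama-type addition, same axial approach) to give methyl (2S)-2-[(3S,6R)-6-methyl-6-(2-oxoethyl)-1,2-dioxan-3-yl]propanoate F4. Wittig methoxymethylenation (Ph3PCH2OMe chloride, KN(SiMe3)2, THF, −78 °C, ylide added cold to outrun β-elimination of the β-peroxy aldehyde) gives methyl (2S)-2-[(3S,6R)-6-(3-methoxyprop-2-en-1-yl)-6-methyl-1,2-dioxan-3-yl]propanoate F5. Mild hydrolysis (aq HCl, THF, 0 °C) gives 12. If only the diastereomer ratio is at fault, the C6 epimers are separated at F4 or 12.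

Step 8 (alkenyllithium addition beside an ester and a peroxide). Excess organolithium may attack the O–O bond or the ester. The fallback replaces the carbanion by a neutral cross-coupling; it sets out from 12, with the tail taken from 18, and comes back at 21, so step 9 is skipped. Pinnick oxidation (NaClO2, NaH2PO4, 2-methylbut-2-ene, t-BuOH/H2O) gives methyl (2S)-2-[(3S,6R)-6-(2-carboxyethyl)-6-methyl-1,2-dioxan-3-yl]propanoate F6. Oxalyl chloride with catalytic DMF in CH2Cl2 at 0 °C gives methyl (2S)-2-[(3S,6R)-6-(3-chloro-3-oxopropyl)-6-methyl-1,2-dioxan-3-yl]propanoate F7. Separately, 18 is lithiated as in step 8 and quenched with Bu3SnCl to give 2-methyl-6-(tributylstannyl)hept-6-en-2-ol F8. Stille acylation of F8 with F7 (Pd(PPh3)4, a zerovalent palladium catalyst, THF, 50 °C) gives 21 directly; monocyclic dialkyl peroxides are known to survive such couplings.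

**Further compounds**

F1 | step 3 | methyl (2S,3R)-3-hydroxy-2,6-dimethylhept-6-enoate | C=C(C)CC[C@@H](O)[C@H](C)C(=O)OC
F2 | step 3 | methyl (2S,3R)-2,6-dimethyl-3-(methylsulfonyloxy)hept-6-enoate | C=C(C)CC[C@@H](OS(C)(=O)=O)[C@H](C)C(=O)OC
F3 | step 3 | methyl (2S,3R)-6-hydroperoxy-6-methoxy-2-methyl-3-(methylsulfonyloxy)heptanoate | COC(C)(OO)CC[C@@H](OS(C)(=O)=O)[C@H](C)C(=O)OC
F4 | step 4 | methyl (2S)-2-[(3S,6R)-6-methyl-6-(2-oxoethyl)-1,2-dioxan-3-yl]propanoate | O=CC[C@@]1(C)CC[C@@H]([C@H](C)C(=O)OC)OO1
F5 | step 4 | methyl (2S)-2-[(3S,6R)-6-(3-methoxyprop-2-en-1-yl)-6-methyl-1,2-dioxan-3-yl]propanoate | COC=CC[C@@]1(C)CC[C@@H]([C@H](C)C(=O)OC)OO1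
F6 | step 8 | methyl (2S)-2-[(3S,6R)-6-(2-carboxyethyl)-6-methyl-1,2-dioxan-3-yl]propanoate | OC(=O)CC[C@@]1(C)CC[C@@H]([C@H](C)C(=O)OC)OO1
F7 | step 8 | methyl (2S)-2-[(3S,6R)-6-(3-chloro-3-oxopropyl)-6-methyl-1,2-dioxan-3-yl]propanoate | ClC(=O)CC[C@@]1(C)CC[C@@H]([C@H](C)C(=O)OC)OO1
F8 | step 8 | 2-methyl-6-(tributylstannyl)hept-6-en-2-ol | C=C(CCCC(C)(C)O)[Sn](CCCC)(CCCC)CCCC
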